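Ring A is built, not decorated: its C1–C2 and C5–C6 bonds are disconnected to 4-chloro-3-methoxycyclobutenone and a methoxyalkyne that already carries ring B through C7. One thermal cascade (ring opening, ketene–alkyne [2+2], ring opening, six-electron closure re-forming C2–C3) should deliver the complete ring. It exploits the fact that the lone free hydroxyl at C2 lies between C3–Cl and the C1 side chain in a ring oxygenated at C2, C4 and C6. The alkyne partner is the TBS ether of the C7 carbinol, with the ring B 4'-hydroxyl masked as a MOM ether. Desilylation, MnO2 oxidation and mild acid finish the synthesis.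

Key step: step 7

Remark: ring A is numbered C1 (bearing carbonyl carbon C7), C2 OH, C3 Cl, C4 OMe, C5 H, C6 OMe; ring B is C1' (on C7), C2' Me, C4' OH, C6' OMe. The target has no stereocenter, so C7 is carried as a racemic carbinol and every transient sp3 centre is racemic and later erased.

Step 1
Reactants: 1 2,4-dihydroxy-6-methylbenzaldehyde
Product: 2 2-hydroxy-4-(methoxymethoxy)-6-methylbenzaldehyde
Conditions: MOMCl (1.05 equiv), i-Pr2NEt, CH2Cl2, 0 °C
Reagents that add atoms: chloromethyl methyl ether (MOMCl), COCCl
Why: Williamson-type O-alkylation should take the 4-hydroxyl, which is the more acidic and accessible one, because the 2-hydroxyl is held in a hydrogen bond to the aldehyde carbonyl.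

Step 2
Reactants: 2 2-hydroxy-4-(methoxymethoxy)-6-methylbenzaldehyde
Product: 3 2-methoxy-4-(methoxymethoxy)-6-methylbenzaldehyde
Conditions: MeI, K2CO3, DMF, rt to 40 °C
Reagents that add atoms: iodomethane, CI
Why: Williamson etherification of the chelated phenol with MeI and K2CO3 in a dipolar solvent is routine for salicylaldehydes and leaves the MOM acetal and the aldehyde untouched.

Step 3
Reactants: 4 chloroacetaldehyde dimethyl acetal
Product: 6 methoxyacetylene, via sodium methoxyacetylide 5 (not isolated)
Conditions: NaNH2 (3.1 equiv), liquid NH3, −33 °C; evaporate NH3; cold saturated aqueous NaCl, −70 °C to rt, distil (bp about 23 °C) into cold THF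
Reagents that add atoms: none
Why: Twofold base-induced β-elimination (loss of MeOH, then of HCl) from the chloroacetal is the standard preparation of alkoxyacetylenes, and the product rests as its sodium acetylide until the aqueous quench.

Step 4
Reactants: 6 methoxyacetylene; 3 2-methoxy-4-(methoxymethoxy)-6-methylbenzaldehyde
Product: 8 3-methoxy-1-[2-methoxy-4-(methoxymethoxy)-6-methylphenyl]prop-2-yn-1-ol (racemic), via lithium methoxyacetylide 7 (not isolated)
Conditions: 6 (1.5 equiv), n-BuLi (1.4 equiv), THF, −78 °C; then 3, −78 to 0 °C; cold water quench, no acid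
Reagents that add atoms: none
Why: 1,2-Addition of a lithium acetylide to an aromatic aldehyde should proceed despite two ortho substituents because the nucleophile is linear and small; the C7 stereocenter forms without control (racemic, later oxidised away), and the base-only work-up avoids Meyer–Schuster rearrangement of the acid-labile ynol ether carbinol.

Step 5
Reactants: 8 3-methoxy-1-[2-methoxy-4-(methoxymethoxy)-6-methylphenyl]prop-2-yn-1-ol (racemic)
Product: 9 tert-butyl({3-methoxy-1-[2-methoxy-4-(methoxymethoxy)-6-methylphenyl]prop-2-yn-1-yl}oxy)dimethylsilane (racemic)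
Conditions: TBSCl (1.5 equiv), imidazole (3 equiv), DMAP (cat.), DMF, rt to 40 °C
Reagents that add atoms: tert-butyldimethylsilyl chloride, CC(C)(C)[Si](C)(C)Cl
Why: Silylation of a secondary alcohol with TBSCl and imidazole in DMF (Corey conditions) runs under mildly basic conditions that the ynol ether, the MOM acetal and the electron-rich benzylic C–O bond should tolerate.

Step 6
Reactants: 6 methoxyacetylene; 10 chloroacetyl chloride
Product: 12 4-chloro-3-methoxycyclobut-2-en-1-one (racemic), via chloroketene 11 (not isolated)
Conditions: 6 (2 equiv), Et3N (1.1 equiv, added over 2 h), Et2O, 0 °C to rt; filter, concentrate cold, use promptly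
Reagents that add atoms: none
Why: Dehydrochlorination of the acid chloride by Et3N gives chloroketene, which should undergo the thermal ketene–alkyne [2+2] cycloaddition with the electron-rich ynol ether, the alkyne CH carbon bonding to the ketene carbonyl carbon so that OMe ends at C3 and Cl at C4; the C4 stereocenter is racemic and is erased in step 7.

Step 7
Reactants: 12 4-chloro-3-methoxycyclobut-2-en-1-one (racemic); 9 tert-butyl({3-methoxy-1-[2-methoxy-4-(methoxymethoxy)-6-methylphenyl]prop-2-yn-1-yl}oxy)dimethylsilane (racemic)
Product: 17 2-chloro-3,5-dimethoxy-6-{[(tert-butyldimethylsilyl)oxy][2-methoxy-4-(methoxymethoxy)-6-methylphenyl]methyl}phenol (racemic), via vinylketene 13 (not isolated), via vinylcyclobutenone 14 (not isolated), via dienylketene 15 (not isolated), via cyclohexadienone 16 (not isolated)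
Conditions: 9 (1 equiv), 12 (2 equiv), toluene (0.5 M), 80 °C then 110 °C, sealed tube, argon
Reagents that add atoms: none
Why: Heat should open 12 by four-electron conrotatory ring opening (Cl turning outward) to vinylketene 13, whose ketene C=C adds across the alkyne of 9 in a [2+2] to give 14; 14 reopens to dienylketene 15, which closes between the ketene carbon (future C2) and the CHCl carbon (future C3) to 16, and enolisation gives the phenol. This is the Danheiser benzannulation of a cyclobutenone with an alkoxyalkyne, applied here to a 4-chloro-3-methoxycyclobutenone and a branched alkyne. Ring A is closed by a thermal six-electron disrotatory electrocyclization after the two intermolecular bonds C1–C2 and C5–C6 have been made in the [2+2] step. No stereocenter is created in 17: the C7 centre of 9 passes through unchanged and racemic, and the sp3 centres of 14 and 16 vanish on ring opening and aromatisation. The selectivity needed is the orientation of the [2+2], secured by the methoxy group, which polarises the alkyne so that the carbon bearing C7 is the nucleophile and bonds to the ketene carbonyl carbon; Cl must end next to the hydroxyl because it sits on C4 of the cyclobutenone, the carbon that rejoins the ketene carbon in the final closure. A methyl ynol ether cannot fragment by retro-ene loss of an alkene at these temperatures, and the silyl-protected carbinol keeps the alkyne electron-rich.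

Step 8
Reactants: 17 2-chloro-3,5-dimethoxy-6-{[(tert-butyldimethylsilyl)oxy][2-methoxy-4-(methoxymethoxy)-6-methylphenyl]methyl}phenol (racemic)
Product: 18 2-chloro-6-{hydroxy[2-methoxy-4-(methoxymethoxy)-6-methylphenyl]methyl}-3,5-dimethoxyphenol (racemic)
Conditions: TBAF (1.5 equiv), AcOH (1.5 equiv), THF, 0 °C to rt
Reagents that add atoms: none
Why: Fluoride-mediated desilylation, driven by the strong Si–F bond and buffered with AcOH so that the medium stays near neutral, should free the C7 hydroxyl while the MOM and methyl ethers stay in place.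

Step 9
Reactants: 18 2-chloro-6-{hydroxy[2-methoxy-4-(methoxymethoxy)-6-methylphenyl]methyl}-3,5-dimethoxyphenol (racemic)
Product: 19 (3-chloro-2-hydroxy-4,6-dimethoxyphenyl)[2-methoxy-4-(methoxymethoxy)-6-methylphenyl]methanone
Conditions: activated MnO2 (excess), CH2Cl2, rt to reflux
Reagents that add atoms: none
Why: MnO2 oxidation of a doubly benzylic alcohol proceeds at neutral pH, the ring B phenol is still masked so that no oxidative phenol coupling to a spirocycle can intervene, and the C7 stereocenter disappears as the carbonyl forms.

Step 10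
Reactants: 19 (3-chloro-2-hydroxy-4,6-dimethoxyphenyl)[2-methoxy-4-(methoxymethoxy)-6-methylphenyl]methanone
Product: 20 (3-chloro-2-hydroxy-4,6-dimethoxyphenyl)(4-hydroxy-2-methoxy-6-methylphenyl)methanone
Conditions: HCl (cat.), MeOH, 40 °C
Reagents that add atoms: none
Why: Acid-catalysed acetal methanolysis should remove the MOM group as dimethoxymethane, while the aryl methyl ethers, the aryl chloride and the now robust diaryl ketone are inert.

Compound list
1 | 2,4-dihydroxy-6-methylbenzaldehyde | Cc1cc(O)cc(O)c1C=O | starting material
2 | 2-hydroxy-4-(methoxymethoxy)-6-methylbenzaldehyde | Cc1cc(OCOC)cc(O)c1C=O | intermediate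
3 | 2-methoxy-4-(methoxymethoxy)-6-methylbenzaldehyde | Cc1cc(OCOC)cc(OC)c1C=O | intermediate
4 | chloroacetaldehyde dimethyl acetal (2-chloro-1,1-dimethoxyethane) | COC(CCl)OC | starting material
5 | sodium methoxyacetylide | COC#C[Na] | intermediate
6 | methoxyacetylene (methoxyethyne) | COC#C | intermediate
7 | lithium methoxyacetylide | COC#C[Li] | intermediate
8 | 3-methoxy-1-[2-methoxy-4-(methoxymethoxy)-6-methylphenyl]prop-2-yn-1-ol (racemic) | COC#CC(O)c1c(C)cc(OCOC)cc1OC | intermediate
9 | tert-butyl({3-methoxy-1-[2-methoxy-4-(methoxymethoxy)-6-methylphenyl]prop-2-yn-1-yl}oxy)dimethylsilane (racemic) | COC#CC(O[Si](C)(C)C(C)(C)C)c1c(C)cc(OCOC)cc1OC | intermediate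
10 | chloroacetyl chloride | ClCC(=O)Cl | starting material
11 | chloroketene | O=C=CCl | intermediate
12 | 4-chloro-3-methoxycyclobut-2-en-1-one (racemic) | O=C1C=C(OC)C1Cl | intermediate
13 | (3Z)-4-chloro-3-methoxybuta-1,3-dien-1-one (vinylketene, Cl trans to the ketene carbon chain) | O=C=C/C(OC)=C/Cl | intermediate
14 | 2-{[(tert-butyldimethylsilyl)oxy][2-methoxy-4-(methoxymethoxy)-6-methylphenyl]methyl}-4-[(Z)-2-chloro-1-methoxyethenyl]-3-methoxycyclobut-2-en-1-one (racemic mixture of diastereomers) | O=C1C(C(O[Si](C)(C)C(C)(C)C)c2c(C)cc(OCOC)cc2OC)=C(OC)C1/C(OC)=C/Cl | intermediate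
15 | (3E,5Z)-2-{[(tert-butyldimethylsilyl)oxy][2-methoxy-4-(methoxymethoxy)-6-methylphenyl]methyl}-6-chloro-3,5-dimethoxyhexa-1,3,5-trien-1-one (dienylketene, racemic) | O=C=C(C(O[Si](C)(C)C(C)(C)C)c1c(C)cc(OCOC)cc1OC)/C(OC)=C\C(OC)=C\Cl | intermediate
16 | 2-{[(tert-butyldimethylsilyl)oxy][2-methoxy-4-(methoxymethoxy)-6-methylphenyl]methyl}-6-chloro-3,5-dimethoxycyclohexa-2,4-dien-1-one (racemic mixture of diastereomers) | O=C1C(C(O[Si](C)(C)C(C)(C)C)c2c(C)cc(OCOC)cc2OC)=C(OC)C=C(OC)C1Cl | intermediate
17 | 2-chloro-3,5-dimethoxy-6-{[(tert-butyldimethylsilyl)oxy][2-methoxy-4-(methoxymethoxy)-6-methylphenyl]methyl}phenol (racemic) | COc1cc(OC)c(C(O[Si](C)(C)C(C)(C)C)c2c(C)cc(OCOC)cc2OC)c(O)c1Cl | intermediate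
18 | 2-chloro-6-{hydroxy[2-methoxy-4-(methoxymethoxy)-6-methylphenyl]methyl}-3,5-dimethoxyphenol (racemic) | COc1cc(OC)c(C(O)c2c(C)cc(OCOC)cc2OC)c(O)c1Cl | intermediate
19 | (3-chloro-2-hydroxy-4,6-dimethoxyphenyl)[2-methoxy-4-(methoxymethoxy)-6-methylphenyl]methanone | COc1cc(OC)c(C(=O)c2c(C)cc(OCOC)cc2OC)c(O)c1Cl | intermediate
20 | (3-chloro-2-hydroxy-4,6-dimethoxyphenyl)(4-hydroxy-2-methoxy-6-methylphenyl)methanone | COc1cc(OC)c(C(=O)c2c(C)cc(O)cc2OC)c(O)c1Cl | target

Total step count: 10. Longest linear sequence: 8 steps (steps 1, 2, 4, 5, 7, 8, 9, 10, from 1 to 20); steps 3 and 6 supply the two small partners.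

Steps most likely to fail

Step 7. Capture of the vinylketene by the branched, congested alkyne carbon may be slower than ketene dimerisation or acylation of the product phenol. The benzylic silyl ether may also ionise at the temperature required. The fallback gives up building ring A and joins the two rings by an aryllithium addition. It sets out from aldehyde 3 and commercial 2-chloro-3,5-dimethoxyphenol. The phenol is converted with MOMCl and i-Pr2NEt into 2-chloro-1,5-dimethoxy-3-(methoxymethoxy)benzene F1. Directed ortho-lithiation (n-BuLi, TMEDA, THF, 0 °C) at the CH flanked by OMOM and OMe should give [3-chloro-4,6-dimethoxy-2-(methoxymethoxy)phenyl]lithium F2. Addition of F2 to 3 should give [3-chloro-4,6-dimethoxy-2-(methoxymethoxy)phenyl][2-methoxy-4-(methoxymethoxy)-6-methylphenyl]methanol F3. Dess–Martin periodinane should oxidise it to [3-chloro-4,6-dimethoxy-2-(methoxymethoxy)phenyl][2-methoxy-4-(methoxymethoxy)-6-methylphenyl]methanone F4. HCl in MeOH then removes both MOM groups, and the fallback rejoins the route at target 20.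

Step 6. Chloroketene may polymerise faster than it is trapped, and the chlorinated vinylogous ester may decompose on isolation. The fallback sets out from methoxyacetylene 6 and uses the better-behaved dichloroketene. Dichloroketene F5, generated from dichloroacetyl chloride and Et3N in Et2O at 0 °C, is trapped by 6 to give 4,4-dichloro-3-methoxycyclobut-2-en-1-one F6. One chlorine is then removed reductively with Zn dust in AcOH at 0 °C, the reduction being stopped at the monochloride, which returns to the route at 12.

Step 9. The heterogeneous oxidation may stall at the congested tetra-ortho-substituted carbinol, or the free ring A phenol may be oxidised in competition. The fallback sets out from 17 and masks that phenol so that a stronger homogeneous oxidant can be used. MOMCl with NaH in DMF at 0 °C should give tert-butyl{[3-chloro-4,6-dimethoxy-2-(methoxymethoxy)phenyl][2-methoxy-4-(methoxymethoxy)-6-methylphenyl]methoxy}dimethylsilane F7. TBAF then frees the carbinol as [3-chloro-4,6-dimethoxy-2-(methoxymethoxy)phenyl][2-methoxy-4-(methoxymethoxy)-6-methylphenyl]methanol F3. Dess–Martin periodinane should give [3-chloro-4,6-dimethoxy-2-(methoxymethoxy)phenyl][2-methoxy-4-(methoxymethoxy)-6-methylphenyl]methanone F4. HCl in MeOH cleaves both MOM ethers, and the fallback rejoins the route at target 20.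

Further compounds
F1 | step 7 | 2-chloro-1,5-dimethoxy-3-(methoxymethoxy)benzene | COCOc1cc(OC)cc(OC)c1Cl
F2 | step 7 | [3-chloro-4,6-dimethoxy-2-(methoxymethoxy)phenyl]lithium | COCOc1c([Li])c(OC)cc(OC)c1Cl
F3 | step 7 | [3-chloro-4,6-dimethoxy-2-(methoxymethoxy)phenyl][2-methoxy-4-(methoxymethoxy)-6-methylphenyl]methanol (racemic) | COCOc1c(C(O)c2c(C)cc(OCOC)cc2OC)c(OC)cc(OC)c1Cl
F4 | step 7 | [3-chloro-4,6-dimethoxy-2-(methoxymethoxy)phenyl][2-methoxy-4-(methoxymethoxy)-6-methylphenyl]methanone | COCOc1c(C(=O)c2c(C)cc(OCOC)cc2OC)c(OC)cc(OC)c1Cl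
F5 | step 6 | dichloroketene | O=C=C(Cl)Cl
F6 | step 6 | 4,4-dichloro-3-methoxycyclobut-2-en-1-one | O=C1C=C(OC)C1(Cl)Cl
F7 | step 9 | tert-butyl{[3-chloro-4,6-dimethoxy-2-(methoxymethoxy)phenyl][2-methoxy-4-(methoxymethoxy)-6-methylphenyl]methoxy}dimethylsilane (racemic) | COCOc1c(C(O[Si](C)(C)C(C)(C)C)c2c(C)cc(OCOC)cc2OC)c(OC)cc(OC)c1Cl
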